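**Plan**

- Retrosynthesis: the chromene C3=C4 bond goes back to a chroman-4-one, the catechol to its bis(benzyl) ether and the indane CH2 (C9) to a CH(OH). The five-membered ring is then cut at two bonds at once, C5–Cb and C9–Ca, which gives aldehyde triflate 20 and cyclobutene 12.
- Enabling feature: ring A (the methoxy arene) carries on the neighbouring carbons C5 and C6 the benzylic ring-fusion CH (Cb) and the CH2 (C9). C5, C6, C9, Ca and Cb form the cyclopentane of the indane, so an ortho-triflyloxy benzaldehyde can deliver both bonds to the two alkene carbons of a cyclobutene.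
- Forward order: the four-membered ring is made first (keteniminium [2+2], then cyclobutene 12) and the pyranone ring is built on phloroglucinol (to 20). The five-membered ring is closed by the nickel-catalysed reductive [3+2] annulation, and the chromene double bond is unmasked in the last step.
- Stereochemistry: Cc comes from the auxiliary-controlled [2+2]. Ca and Cb follow from Cc in the annulation (attack anti to the catechol aryl, syn addition, enforced cis 5/4 fusion). The carbinol centres at C9 and C4 are transient.

Key step: step 10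

Labels: ring A positions follow chromanone numbering (O1, C2, C3, C4, C4a, C5–C8, C8a). Ca is the ring-fusion carbon next to CMe2, Cb the benzylic ring-fusion carbon, Cc the cyclobutane carbon bearing the catechol aryl, Cd the CMe2 carbon, and C9 the one-carbon bridge between C6 and Ca.

Assumption: the (2R,5R)-amide 5 is taken to lead to (R)-9. If the sense of induction proves opposite, the (2S,5S)-amine replaces 4 and nothing else changes.

**Route**

Step 1
Reactants: 1 3,4-bis(benzyloxy)benzaldehyde
Product: 2 1,2-bis(benzyloxy)-4-vinylbenzene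
Conditions: Ph3PCH3Br, KOtBu, THF, 0 °C → rt
Reagents that add atoms: methyltriphenylphosphonium bromide, C[P+](c1ccccc1)(c1ccccc1)c1ccccc1.[Br-]
Why: Wittig methylenation of an aromatic aldehyde by the non-stabilised ylide, to which the benzyl ethers are inert.

Step 2
Reactants: 3 isobutyryl chloride; 4 (2R,5R)-2,5-dimethylpyrrolidine
Product: 5 1-[(2R,5R)-2,5-dimethylpyrrolidin-1-yl]-2-methylpropan-1-one
Conditions: Et3N, CH2Cl2, 0 °C → rt
Reagents that add atoms: none
Why: N-acylation of a secondary amine by an acid chloride (Schotten–Baumann type), which leaves the two stereocentres of the amine untouched.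

Step 3
Reactants: 5 1-[(2R,5R)-2,5-dimethylpyrrolidin-1-yl]-2-methylpropan-1-one; 2 1,2-bis(benzyloxy)-4-vinylbenzene
Product: 9 (3R)-3-[3,4-bis(benzyloxy)phenyl]-2,2-dimethylcyclobutan-1-one, via triflyloxyiminium triflate 6 (not isolated), via keteniminium triflate 7 (not isolated), via cyclobutaniminium triflate 8 (not isolated)
Conditions: Tf2O, 2,6-di-tert-butyl-4-methylpyridine, CH2Cl2, −20 °C → rt; then aq. NaHCO3, 40 °C
Reagents that add atoms: water, O
Why: Keteniminium–alkene [2+2] cycloaddition in which the electrophilic central carbon bonds to the styrene CH2 and the CMe2 carbon to the benzylic carbon, so that hydrolysis should give the 2,2-dimethyl-3-aryl ketone, the C2-symmetric pyrrolidine shielding one face of approach and thereby setting the aryl-bearing stereocentre.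

Step 4
Reactants: 9 (3R)-3-[3,4-bis(benzyloxy)phenyl]-2,2-dimethylcyclobutan-1-one
Product: 11 (3R)-3-[3,4-bis(benzyloxy)phenyl]-4,4-dimethylcyclobut-1-en-1-yl trifluoromethanesulfonate, via potassium enolate 10 (not isolated)
Conditions: KN(SiMe3)2, THF, −78 °C (ketone added to base); then PhNTf2, −78 → 0 °C
Reagents that add atoms: N-phenylbis(trifluoromethanesulfonimide), O=S(=O)(N(c1ccccc1)S(=O)(=O)C(F)(F)F)C(F)(F)F
Why: Enol triflate formation by deprotonation at the only enolisable position (the ring CH2) and O-sulfonylation of the enolate, the stereocentre being β to the carbonyl and therefore not at risk.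

Step 5
Reactants: 11 (3R)-3-[3,4-bis(benzyloxy)phenyl]-4,4-dimethylcyclobut-1-en-1-yl trifluoromethanesulfonate
Product: 12 (4S)-4-[3,4-bis(benzyloxy)phenyl]-3,3-dimethylcyclobut-1-ene
Conditions: Pd(OAc)2 (5 mol %), PPh3, HCO2H, Bu3N, DMF, 40 °C
Reagents that add atoms: none
Why: Palladium-catalysed formate reduction of a vinyl triflate (oxidative addition, decarboxylation of the formate complex of divalent palladium, C–H reductive elimination), run at mild temperature so that the cyclobutene does not undergo electrocyclic opening.

Step 6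
Reactants: 13 phloroglucinol; 14 3-methylbut-2-enoic acid
Product: 16 5,7-dihydroxy-2,2-dimethylchroman-4-one, via acylphloroglucinol enone 15 (not isolated)
Conditions: P2O5, MeSO3H, 70 °C
Reagents that add atoms: none
Why: Friedel–Crafts acylation of the symmetric triphenol followed in the same flask by intramolecular oxa-Michael addition of an ortho hydroxyl, so no regiochemical question arises.

Step 7
Reactants: 16 5,7-dihydroxy-2,2-dimethylchroman-4-one
Product: 17 5-hydroxy-7-methoxy-2,2-dimethylchroman-4-one
Conditions: MeI (1.05 equiv), K2CO3 (1.1 equiv), acetone, rt → 40 °C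
Reagents that add atoms: iodomethane, CI
Why: Williamson methylation that should select the 7-OH because the 5-OH is held in a hydrogen bond to the C4 carbonyl.

Step 8
Reactants: 17 5-hydroxy-7-methoxy-2,2-dimethylchroman-4-one
Product: 19 5-hydroxy-7-methoxy-2,2-dimethyl-4-oxochroman-6-carbaldehyde, via hydroxymethyl phenol 18 (not isolated)
Conditions: MgCl2, Et3N, (CH2O)n, MeCN, reflux; then 1 M HCl
Reagents that add atoms: paraformaldehyde (as formaldehyde), C=O
Why: Magnesium-mediated ortho-formylation of a phenol (Casnati–Skattebøl), in which the magnesium phenoxide delivers coordinated formaldehyde to C6, the only free position ortho to the 5-OH, and a second formaldehyde oxidises the hydroxymethyl phenol by hydride transfer.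

Step 9
Reactants: 19 5-hydroxy-7-methoxy-2,2-dimethyl-4-oxochroman-6-carbaldehyde
Product: 20 6-formyl-7-methoxy-2,2-dimethyl-4-oxochroman-5-yl trifluoromethanesulfonate
Conditions: Tf2O, pyridine, CH2Cl2, −10 → 0 °C
Reagents that add atoms: trifluoromethanesulfonic anhydride, O=S(=O)(OS(=O)(=O)C(F)(F)F)C(F)(F)F
Why: O-sulfonylation of an acidic ortho-acyl phenol to the aryl triflate, a standard activation that the aldehyde and ketone tolerate.

Step 10
Reactants: 20 6-formyl-7-methoxy-2,2-dimethyl-4-oxochroman-5-yl trifluoromethanesulfonate; 12 (4S)-4-[3,4-bis(benzyloxy)phenyl]-3,3-dimethylcyclobut-1-ene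
Product: 21 benzyl-protected tetracyclic indanol (chromanone ring A with C5–Cb and C6–C9(OH)–Ca bonds; cis-fused at Ca/Cb; 3,4-bis(benzyloxy)phenyl on Cc trans to ring A; OH cis to the Ca hydrogen; C9 S, Ca S, Cb S, Cc S)
Conditions: Ni(cod)2 (10 mol %), dppe (12 mol %), Zn (2 equiv), MeCN/THF, 25–40 °C; then aq. NH4Cl
Reagents that add atoms: none
Why: Proposed new method: zerovalent nickel should insert into the C5–OTf bond of 20 (activated by its two flanking carbonyl groups), the aryl–nickel species should add syn across the strained C=C of 12, and the secondary alkyl–nickel so formed, which cannot undergo β-hydride elimination because one neighbour is the quaternary Cd and the other holds its hydrogen anti to nickel, should add to the C6 formyl group before Zn returns divalent nickel to zerovalent nickel. The closest known reaction type is the nickel- or cobalt-catalysed reductive carbocyclisation of ortho-halo aryl aldehydes and ketones with alkynes, acrylates and strained bicyclic alkenes to indenols and indanols, for which a monocyclic cyclobutene has not been shown as partner. The cyclopentane closes by 5-exo-trig addition of the nickel-bearing carbon Ca to the aldehyde carbon, and because both new bonds reach the same face of the four-membered ring only a cis 5/4 fusion can form. Ca and Cb are controlled by the existing stereocentre Cc of 12 (approach anti to the catechol aryl, then syn addition), while C9 is expected to carry its OH on the convex face through the four-centre insertion geometry, although either epimer serves since step 11 removes this centre. The step needs regioselective insertion (ring A to the alkene carbon next to Cc, nickel to the one next to Cd), which the di-ortho-substituted aryl group should secure by avoiding the carbon whose neighbour shows a methyl group on either face, and it needs capture by the aldehyde in preference to the C4 ketone, which the higher electrophilicity of the formyl group and the vinylogous-ester character of the ketone should secure. The temperature is kept at or below 40 °C so that 12 does not open to the diene.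

Step 11
Reactants: 21 benzyl-protected tetracyclic indanol
Product: 22 benzyl-protected indane chromanone (C9 now CH2; Ca S, Cb R, Cc S)
Conditions: Et3SiH, BF3·OEt2, CH2Cl2, −78 → −30 °C
Reagents that add atoms: none
Why: Ionic hydrogenation in which the benzylic alcohol ionises to a cation stabilised by the ortho methoxy group and the para ring oxygen and is reduced by the silane, the low temperature sparing the chromanone and the benzyl ethers and the ring-fusion centres not being involved.

Step 12
Reactants: 22 benzyl-protected indane chromanone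
Product: 23 catechol chromanone (both benzyl ethers cleaved; Ca S, Cb R, Cc S)
Conditions: H2 (1 atm), 10% Pd/C, EtOAc/MeOH, rt
Reagents that add atoms: none
Why: Hydrogenolysis of benzyl aryl ethers over Pd/C under neutral conditions, which should leave the aryl ketone and the cyclobutane intact.

Step 13
Reactants: 23 catechol chromanone
Product: 24 catechol chroman-4-ol (mixture of C4 epimers; Ca S, Cb R, Cc S)
Conditions: NaBH4 (excess), MeOH/THF, 0 °C → rt
Reagents that add atoms: none
Why: Borohydride reduction of the aryl ketone to the benzylic alcohol, whose new C4 centre is erased in the next step.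

Step 14
Reactants: 24 catechol chroman-4-ol
Product: 25 CNP0207533.1 (7-methoxy-2,2-dimethyl-2H-chromene bridged at C5/C6 into the cis-fused cyclobuta-indane; 3,4-dihydroxyphenyl on Cc trans to ring A; Ca S, Cb R, Cc S)
Conditions: p-TsOH·H2O (cat.), toluene (dilute, degassed), 60 °C
Reagents that add atoms: none
Why: Acid-catalysed E1 dehydration of a 4-chromanol through the benzylic cation stabilised by O1 and the 7-methoxy group, the standard chromanone-to-chromene endgame, which does not touch the cyclobutane stereocentres.

**Compound list**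

1 | 3,4-bis(benzyloxy)benzaldehyde | O=Cc1ccc(OCc2ccccc2)c(OCc2ccccc2)c1 | starting material
2 | 1,2-bis(benzyloxy)-4-vinylbenzene | C=Cc1ccc(OCc2ccccc2)c(OCc2ccccc2)c1 | intermediate
3 | isobutyryl chloride | CC(C)C(Cl)=O | starting material
4 | (2R,5R)-2,5-dimethylpyrrolidine | C[C@@H]1CC[C@@H](C)N1 | starting material
5 | 1-[(2R,5R)-2,5-dimethylpyrrolidin-1-yl]-2-methylpropan-1-one | C[C@@H]1CC[C@@H](C)N1C(=O)C(C)C | intermediate
6 | triflyloxyiminium triflate from 5 | C[C@@H]1CC[C@@H](C)[N+]1=C(OS(=O)(=O)C(F)(F)F)C(C)C.[O-]S(=O)(=O)C(F)(F)F | intermediate (not isolated)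
7 | keteniminium triflate | C[C@@H]1CC[C@@H](C)[N+]1=C=C(C)C.[O-]S(=O)(=O)C(F)(F)F | intermediate (not isolated)
8 | cyclobutaniminium triflate | C[C@@H]1CC[C@@H](C)[N+]1=C2C[C@H](c3ccc(OCc4ccccc4)c(OCc4ccccc4)c3)C2(C)C.[O-]S(=O)(=O)C(F)(F)F | intermediate (not isolated)
9 | (3R)-3-[3,4-bis(benzyloxy)phenyl]-2,2-dimethylcyclobutan-1-one | O=C1C[C@H](c2ccc(OCc3ccccc3)c(OCc3ccccc3)c2)C1(C)C | intermediate
10 | potassium enolate of 9 | [K+].[O-]C1=C[C@H](c2ccc(OCc3ccccc3)c(OCc3ccccc3)c2)C1(C)C | intermediate (not isolated)
11 | (3R)-3-[3,4-bis(benzyloxy)phenyl]-4,4-dimethylcyclobut-1-en-1-yl trifluoromethanesulfonate | O=S(=O)(OC1=C[C@H](c2ccc(OCc3ccccc3)c(OCc3ccccc3)c2)C1(C)C)C(F)(F)F | intermediate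
12 | (4S)-4-[3,4-bis(benzyloxy)phenyl]-3,3-dimethylcyclobut-1-ene | C1=C[C@H](c2ccc(OCc3ccccc3)c(OCc3ccccc3)c2)C1(C)C | intermediate
13 | phloroglucinol | Oc1cc(O)cc(O)c1 | starting material
14 | 3-methylbut-2-enoic acid | CC(C)=CC(O)=O | starting material
15 | 3-methyl-1-(2,4,6-trihydroxyphenyl)but-2-en-1-one | CC(C)=CC(=O)c1c(O)cc(O)cc1O | intermediate (not isolated)
16 | 5,7-dihydroxy-2,2-dimethylchroman-4-one | CC1(C)CC(=O)c2c(O)cc(O)cc2O1 | intermediate
17 | 5-hydroxy-7-methoxy-2,2-dimethylchroman-4-one | COc1cc(O)c2C(=O)CC(C)(C)Oc2c1 | intermediate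
18 | 5-hydroxy-6-(hydroxymethyl)-7-methoxy-2,2-dimethylchroman-4-one | COc1cc2OC(C)(C)CC(=O)c2c(O)c1CO | intermediate (not isolated)
19 | 5-hydroxy-7-methoxy-2,2-dimethyl-4-oxochroman-6-carbaldehyde | COc1cc2OC(C)(C)CC(=O)c2c(O)c1C=O | intermediate
20 | 6-formyl-7-methoxy-2,2-dimethyl-4-oxochroman-5-yl trifluoromethanesulfonate | COc1cc2OC(C)(C)CC(=O)c2c(OS(=O)(=O)C(F)(F)F)c1C=O | intermediate
21 | benzyl-protected tetracyclic indanol (C9 S, Ca S, Cb S, Cc S) | COc1cc2OC(C)(C)CC(=O)c2c2c1[C@@H](O)[C@H]1[C@@H]2[C@H](c2ccc(OCc3ccccc3)c(OCc3ccccc3)c2)C1(C)C | intermediate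
22 | benzyl-protected indane chromanone (Ca S, Cb R, Cc S) | COc1cc2OC(C)(C)CC(=O)c2c2c1C[C@H]1[C@@H]2[C@H](c2ccc(OCc3ccccc3)c(OCc3ccccc3)c2)C1(C)C | intermediate
23 | catechol chromanone (Ca S, Cb R, Cc S) | COc1cc2OC(C)(C)CC(=O)c2c2c1C[C@H]1[C@@H]2[C@H](c2ccc(O)c(O)c2)C1(C)C | intermediate
24 | catechol chroman-4-ol, C4 epimers (Ca S, Cb R, Cc S) | COc1cc2OC(C)(C)CC(O)c2c2c1C[C@H]1[C@@H]2[C@H](c2ccc(O)c(O)c2)C1(C)C | intermediate
25 | CNP0207533.1 (Ca S, Cb R, Cc S) | COc1cc2c(c3c1C[C@H]1[C@@H]3[C@H](c3ccc(O)c(O)c3)C1(C)C)C=CC(C)(C)O2 | target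

**Count**

Total steps: 14. Longest linear sequence: 9 steps (steps 6, 7, 8, 9, 10, 11, 12, 13, 14; the cyclobutene arm through steps 1 or 2, 3, 4, 5 is equally long).

**Steps most likely to fail**

1. Step 10. The aryl–nickel species may be reduced or homocoupled before it inserts the hindered cyclobutene. Insertion may also take the reverse regiochemistry and end in β-hydride elimination, or the alkyl–nickel may be captured by the C4 ketone. The fallback uses known reactions and reverses the roles: ring A enters as a nucleophile and the bridging carbon C9 comes from the four-membered ring. It sets out from enol triflate 11 and phenol 17 and comes back at indanol 21. Palladium-catalysed formylation of 11 (Pd(PPh3)4, CO 1 atm, Bu3SnH, THF, 50 °C) should give (3R)-3-[3,4-bis(benzyloxy)phenyl]-4,4-dimethylcyclobut-1-ene-1-carbaldehyde F1. Triflation of 17 (Tf2O, pyridine, CH2Cl2) should give 7-methoxy-2,2-dimethyl-4-oxochroman-5-yl trifluoromethanesulfonate F2, and Miyaura borylation (B2pin2, PdCl2(dppf), KOAc, dioxane, 80 °C) should turn it into the pinacol boronate F3. Rhodium-catalysed conjugate addition of F3 to F1 ([Rh(cod)OH]2, dioxane/H2O, 40 °C) should place ring A on the β-carbon anti to the catechol aryl and give the 2-aryl-cyclobutanecarbaldehyde F4, whose α-centre can equilibrate through the enol. BF3·OEt2 (CH2Cl2, −78 °C) should then close the cis aldehyde onto C6 of ring A (intramolecular Friedel–Crafts hydroxyalkylation, ortho to the methoxy group and para to O1) to give 21.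

2. Step 11. Ionisation next to the four-membered ring may be followed by ring expansion of the cyclobutylcarbinyl cation before hydride transfer, and the silane may also reduce the chromanone carbonyl. The fallback replaces the cation by a radical, sets out from 21 and comes back at 22. Acylation of 21 (PhOC(S)Cl, pyridine, DMAP, CH2Cl2, rt) should give the O-phenyl thionocarbonate F5. Barton–McCombie reduction (Bu3SnH, AIBN, toluene, 80 °C) should then give 22, since a benzylic radical is trapped by the stannane faster than a cyclobutylcarbinyl radical opens.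

3. Step 8. The chelated phenol may react sluggishly, the electrophile may enter para to the 5-OH at C8, or formaldehyde may be taken up at C3 next to the ketone. The fallback delivers the carbon by a sigmatropic shift that can only reach C6, sets out from 17 and comes back at 19. O-Allylation (allyl bromide, K2CO3, DMF, 60 °C) should give 5-(allyloxy)-7-methoxy-2,2-dimethylchroman-4-one F6. Claisen rearrangement (N,N-diethylaniline, 190 °C; C4a is blocked) should give 6-allyl-5-hydroxy-7-methoxy-2,2-dimethylchroman-4-one F7. Alkene isomerisation (PdCl2(MeCN)2 cat., toluene, 60 °C) should give 5-hydroxy-7-methoxy-2,2-dimethyl-6-[(E)-prop-1-enyl]chroman-4-one F8, and Lemieux–Johnson cleavage (OsO4 cat., NaIO4, 2,6-lutidine, dioxane/H2O) should give 19.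

**Further compounds**

F1 | step 10 | (3R)-3-[3,4-bis(benzyloxy)phenyl]-4,4-dimethylcyclobut-1-ene-1-carbaldehyde | O=CC1=C[C@H](c2ccc(OCc3ccccc3)c(OCc3ccccc3)c2)C1(C)C
F2 | step 10 | 7-methoxy-2,2-dimethyl-4-oxochroman-5-yl trifluoromethanesulfonate | COc1cc2OC(C)(C)CC(=O)c2c(OS(=O)(=O)C(F)(F)F)c1
F3 | step 10 | 7-methoxy-2,2-dimethyl-5-(4,4,5,5-tetramethyl-1,3,2-dioxaborolan-2-yl)chroman-4-one | COc1cc2OC(C)(C)CC(=O)c2c(B3OC(C)(C)C(C)(C)O3)c1
F4 | step 10 | 2-(7-methoxy-2,2-dimethyl-4-oxochroman-5-yl)-3-[3,4-bis(benzyloxy)phenyl]-4,4-dimethylcyclobutane-1-carbaldehyde (aldehyde cis to ring A, aryl groups trans) | O=C[C@H]1[C@@H](c2cc(OC)cc3OC(C)(C)CC(=O)c23)[C@H](c2ccc(OCc3ccccc3)c(OCc3ccccc3)c2)C1(C)C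
F5 | step 11 | O-phenyl thionocarbonate of indanol 21 | COc1cc2OC(C)(C)CC(=O)c2c2c1[C@@H](OC(=S)Oc1ccccc1)[C@H]1[C@@H]2[C@H](c2ccc(OCc3ccccc3)c(OCc3ccccc3)c2)C1(C)C
F6 | step 8 | 5-(allyloxy)-7-methoxy-2,2-dimethylchroman-4-one | C=CCOc1cc(OC)cc2OC(C)(C)CC(=O)c12
F7 | step 8 | 6-allyl-5-hydroxy-7-methoxy-2,2-dimethylchroman-4-one | C=CCc1c(O)c2C(=O)CC(C)(C)Oc2cc1OC
F8 | step 8 | 5-hydroxy-7-methoxy-2,2-dimethyl-6-[(E)-prop-1-enyl]chroman-4-one | C/C=C/c1c(O)c2C(=O)CC(C)(C)Oc2cc1OC
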